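**Retrosynthetic overview**
1. The cyclobutane and cyclopentane rings open together by a retro-[2+2] to an achiral (E)-prenylstilbene. In the forward direction, one catalytic enantioselective radical-cation [2+2] on the unprotected catechol sets all three stereocentres in the last step.
2. The stilbene C=C is cut by a Heck disconnection into a 5-bromochromene and 4-vinylcatechol, which is released in the flask from caffeic acid.
3. The prenyl group comes from C–H metalation between Br and OMe, followed by prenyl bromide.
4. The pyran ring comes from oxa-6π closure of the prenyl-type ortho-quinone methide made from 3-bromo-5-methoxyphenol and prenal.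
5. Ring order: the pyran ring first, then the cyclopentane and cyclobutane together in the final step.

Assumption: the sense of induction of the chiral anion cannot be predicted for this new substrate. Both enantiomers are equally available, and the anion used is assumed to be the one that delivers 14.

**Step 1**
Reactants: 1 3-bromo-5-methoxyphenol; 2 3-methylbut-2-enal (prenal)
Product: 5 5-bromo-7-methoxy-2,2-dimethyl-2H-chromene, via benzodioxaborinine 3 (not isolated), via ortho-quinone methide 4 (not isolated)
Conditions: PhB(OH)2 (1.0 equiv, recovered), AcOH (cat.), toluene, reflux, Dean–Stark, 24 h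
Reagents that add atoms: none
Why: Boronate-templated ortho-hydroxyalkylation of the phenol gives 3, thermal loss of PhBO gives the same ortho-quinone methide 4 that dehydrogenation of an ortho-prenylphenol would give, and oxa-6π electrocyclisation closes the pyran; attack goes para to OMe (next to Br) rather than between the two oxygens, which is the usual orientation of 3-alkoxyphenols, and no stereocentre is formed.

**Step 2**
Reactants: 5 5-bromo-7-methoxy-2,2-dimethyl-2H-chromene; 6 1-bromo-3-methylbut-2-ene (prenyl bromide)
Product: 9 5-bromo-7-methoxy-2,2-dimethyl-6-(3-methylbut-2-en-1-yl)-2H-chromene, via aryllithium 7 (not isolated), via arylmagnesium bromide 8 (not isolated)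
Conditions: LiN(i-Pr)2 (LDA, commercial solution, 1.15 equiv), THF, −78 °C, 1 h (5 added to the base); MgBr2·OEt2 (1.2 equiv), −78 °C; CuBr·SMe2 (5 mol%), 6 (1.5 equiv), −78 to 0 °C
Reagents that add atoms: none
Why: In this directed ortho-metalation the amide base removes only the most acidic ring proton, H-6 flanked by Br and OMe (H-8 between two alkoxy groups is not acidified by halogen), Li-to-Mg exchange prevents aryne formation on warming, and allylation of the primary allylic bromide catalysed by monovalent copper (SN2) gives the linear prenyl arene.

**Step 3**
Reactants: 9 5-bromo-7-methoxy-2,2-dimethyl-6-(3-methylbut-2-en-1-yl)-2H-chromene; 10 caffeic acid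
Product: 12 4-{(E)-2-[7-methoxy-2,2-dimethyl-6-(3-methylbut-2-en-1-yl)-2H-chromen-5-yl]ethenyl}benzene-1,2-diol, via 4-vinylcatechol 11 (not isolated)
Conditions: 10 (2 equiv), Et3N (5 equiv), BHT (2 mol%), DMF, 100 °C, 2 h; then 9, Pd(OAc)2 (5 mol%), P(t-Bu)3·HBF4 (10 mol%), 100 °C, 12 h, argon
Reagents that add atoms: none
Why: Amine-promoted decarboxylation of the 4-hydroxycinnamic acid through its para-quinone methide tautomer gives styrene 11, which enters a Mizoroki–Heck coupling in which the bulky electron-rich phosphine lets zerovalent palladium insert into the di-ortho-substituted C–Br bond, syn insertion and syn β-hydride elimination give only the E-alkene, and the weak amine base leaves the catechol protonated.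

**Step 4**
Reactants: 12 4-{(E)-2-[7-methoxy-2,2-dimethyl-6-(3-methylbut-2-en-1-yl)-2H-chromen-5-yl]ethenyl}benzene-1,2-diol
Product: 14 target CNP0207533.1 (cis-fused cyclobuta[a]indane-chromene with exo 3,4-dihydroxyphenyl group; S at the ring-fusion CH next to CH2; R at the benzylic ring-fusion CH; S at the aryl-bearing CH), via stilbene radical cation 13 (not isolated)
Conditions: [2,3,6,7-tetramethoxy-9-(2-methylphenyl)thioxanthylium][IDPi] (2.5 mol%; IDPi = BINOL-derived imidodiphosphorimidate anion with 3,3'-aryl walls and N-triflyl groups, of the enantiomeric series that gives 14), CH2Cl2 (0.02 mol/L), −78 °C, green LEDs (525 nm), argon, 24–48 h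
Reagents that add atoms: none
Why: Proposed new method: green light excites only the thioxanthylium cation, which oxidises the electron-rich stilbene of 12 to radical cation 13; in cold CH2Cl2 this species can exist only as a contact ion pair with the confined chiral anion, anchored by hydrogen bonds from its strongly acidified catechol OH groups, so the tethered prenyl alkene attacks one face of the stilbene carbon bound to ring A (5-exo, leaving spin and charge on the catechol-stabilised benzylic carbon and the tertiary carbon), the four-membered ring closes, and electron return from the reduced dye or from another molecule of 12 releases 14; the one-carbon tether enforces the cis ring fusion, stepwise closure places the catechol ring on the convex face trans to ring A, and the anion fixes the absolute configuration; the closest known reaction types are the photoredox radical-cation [2+2] cycloaddition of tethered styrenes and the asymmetric counteranion-directed photoredox [2+2] cross-cycloaddition of anethole-type styrenes, and the same bonds form thermally (as a racemate) in closely related free-phenol prenylstilbenes.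

**Compound list**
1 | 3-bromo-5-methoxyphenol | COc1cc(O)cc(Br)c1 | starting material
2 | 3-methylbut-2-enal (prenal) | CC(C)=CC=O | starting material
3 | 5-bromo-7-methoxy-4-(2-methylprop-1-en-1-yl)-2-phenyl-4H-1,3,2-benzodioxaborinine (racemic, transient) | COc1cc(Br)c2C(C=C(C)C)OB(c3ccccc3)Oc2c1 | intermediate
4 | (6E)-5-bromo-3-methoxy-6-(3-methylbut-2-en-1-ylidene)cyclohexa-2,4-dien-1-one (ortho-quinone methide, vinyl group cis to C=O) | COC1=CC(=O)/C(=C\C=C(C)C)C(Br)=C1 | intermediate
5 | 5-bromo-7-methoxy-2,2-dimethyl-2H-chromene | COc1cc(Br)c2C=CC(C)(C)Oc2c1 | intermediate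
6 | 1-bromo-3-methylbut-2-ene (prenyl bromide) | CC(C)=CCBr | starting material
7 | (5-bromo-7-methoxy-2,2-dimethyl-2H-chromen-6-yl)lithium | COc1cc2OC(C)(C)C=Cc2c(Br)c1[Li] | intermediate
8 | (5-bromo-7-methoxy-2,2-dimethyl-2H-chromen-6-yl)magnesium bromide | COc1cc2OC(C)(C)C=Cc2c(Br)c1[Mg]Br | intermediate
9 | 5-bromo-7-methoxy-2,2-dimethyl-6-(3-methylbut-2-en-1-yl)-2H-chromene | COc1cc2OC(C)(C)C=Cc2c(Br)c1CC=C(C)C | intermediate
10 | caffeic acid, (E)-3-(3,4-dihydroxyphenyl)prop-2-enoic acid | OC(=O)/C=C/c1ccc(O)c(O)c1 | starting material
11 | 4-ethenylbenzene-1,2-diol (4-vinylcatechol) | C=Cc1ccc(O)c(O)c1 | intermediate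
12 | 4-{(E)-2-[7-methoxy-2,2-dimethyl-6-(3-methylbut-2-en-1-yl)-2H-chromen-5-yl]ethenyl}benzene-1,2-diol | COc1cc2OC(C)(C)C=Cc2c(/C=C/c2ccc(O)c(O)c2)c1CC=C(C)C | intermediate
13 | radical cation of 12 (drawn as the protonated para-quinone methide with the spin on the carbon bound to ring A; counterion is the IDPi anion) | COc1cc2OC(C)(C)C=Cc2c([CH]C=C2C=CC(=[OH+])C(O)=C2)c1CC=C(C)C | intermediate
14 | CNP0207533.1 (S at the ring-fusion CH next to CH2, R at the benzylic ring-fusion CH, S at the aryl-bearing CH; cis fusion, catechol ring trans to ring A) | COc1cc2c(c3c1C[C@H]1[C@@H]3[C@H](c3ccc(O)c(O)c3)C1(C)C)C=CC(C)(C)O2 | target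

**Totals**
- Total step count: 4.
- Longest linear sequence: 4 (1 → 5 → 9 → 12 → 14).

**The three steps most likely to fail**

**Step 4 (highest risk).**
- The stereodetermining bond forms several bonds away from the hydrogen-bond anchor, so the enantiomeric ratio may be modest.
- 13 may lose a proton to give the neutral phenoxyl radical.
- Oxidation of the product could reopen the cyclobutane.

The fallback gives up asymmetric catalysis for resolution. It sets out from 12 and comes back at 14. Heating 12 in degassed o-xylene at 180 °C in a sealed tube triggers the thermal formal [2+2] typical of free para-hydroxy prenylstilbenes. This gives the racemic cycloadduct F1 with the same relative configuration. Preparative supercritical-fluid chromatography on an amylose tris(3,5-dimethylphenylcarbamate) phase then delivers 14.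

**Step 3.**
- Free 11 can polymerise or be oxidised.
- Catecholate can bind divalent palladium.
- Any cyclobutane formed thermally at 100 °C is racemic and must be removed by chromatography before step 4.

The fallback gives up the protecting-group-free one-pot coupling. It sets out from 10 (with 9) and comes back at 12. After the decarboxylation to 11, acetic anhydride is added to the cooled solution to give 4-ethenylbenzene-1,2-diyl diacetate F2, a storable styrene that is purified. A separate Heck coupling of F2 with 9 (Pd(OAc)2, P(t-Bu)3·HBF4, Et3N, dioxane, 90 °C) gives the stilbene diacetate F3. Methanolysis (K2CO3 cat., MeOH, 0 °C, argon) then gives 12.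

**Step 1.**
- The condensation may give a substantial amount of the 7-bromo-5-methoxy regioisomer.

The fallback replaces the electrophilic condensation with a sigmatropic route. It sets out from 1 and comes back at 5. O-Alkylation of 1 with 3-chloro-3-methylbut-1-yne (DBU, CuCl2 1 mol%, MeCN, 0 °C) gives the aryl propargyl ether 1-bromo-3-methoxy-5-[(2-methylbut-3-yn-2-yl)oxy]benzene F4.

Heating F4 in N,N-diethylaniline at 180 °C starts the aromatic propargyl Claisen cascade. Both meta substituents steer the [3,3] shift to the carbon between O and Br: the withdrawing Br directs towards itself and the donating OMe directs away from itself. The cascade passes through the allenylphenol 3-bromo-5-methoxy-2-(3-methylbuta-1,2-dien-1-yl)phenol F5. A 1,5-hydrogen shift in F5 gives the same ortho-quinone methide 4, which closes to 5.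

**Further compounds**
F1 | step 4 | racemic cycloadduct (1:1 mixture of 14 and its enantiomer) | COc1cc2c(c3c1C[C@H]1[C@@H]3[C@H](c3ccc(O)c(O)c3)C1(C)C)C=CC(C)(C)O2.COc1cc2c(c3c1C[C@@H]1[C@H]3[C@@H](c3ccc(O)c(O)c3)C1(C)C)C=CC(C)(C)O2
F2 | step 3 | 4-ethenylbenzene-1,2-diyl diacetate | C=Cc1ccc(OC(C)=O)c(OC(C)=O)c1
F3 | step 3 | 4-{(E)-2-[7-methoxy-2,2-dimethyl-6-(3-methylbut-2-en-1-yl)-2H-chromen-5-yl]ethenyl}benzene-1,2-diyl diacetate | COc1cc2OC(C)(C)C=Cc2c(/C=C/c2ccc(OC(C)=O)c(OC(C)=O)c2)c1CC=C(C)C
F4 | step 1 | 1-bromo-3-methoxy-5-[(2-methylbut-3-yn-2-yl)oxy]benzene | COc1cc(Br)cc(OC(C)(C)C#C)c1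
F5 | step 1 | 3-bromo-5-methoxy-2-(3-methylbuta-1,2-dien-1-yl)phenol | COc1cc(O)c(C=C=C(C)C)c(Br)c1
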